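**Retrosynthetic overview**

1. Atom labels follow tricyclo[5.3.1.0^{1,5}]undecane: ring A = trione ring (C1, C11, C7, C8, C9, C10), ring B = cyclopentanone (C1, C5, C6, C7, C11), ring C = cyclopentane (C1–C5). Ring C is cut at C1–C5 and C3–C4, giving a spiro vinylcyclopropane (C1, C2, C3) on a monocyclic ring A plus the prenyl alkene C5=C4 held on C7 through C6.
2. The enabling feature: C1 lies between the C10 and C11 carbonyls, so the cyclopropane bond C1–C3 opens to a dicarbonyl-stabilised C1 radical once a thiyl radical adds to the vinyl group on C3; that vinyl group later becomes the acetyl group.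
3. Ring order: ring A (bought as an arene, dearomatised when C7 is quaternised) → spirocyclopropane → ring B (C1–C5) and ring C (C3–C4, three-membered → five-membered) in one radical chain operation.
4. After the cascade: C9 is prenylated from the face of the C11 bridge, the vinyl group is oxidised to acetyl, and C3 is set last through the ring C enone and conjugate reduction.
5. Absolute configuration enters at C7 (asymmetric alkylative dearomatisation); C1, C5, C9 and C3 are relayed from it.

Key step: step 4

Remark: enolised di- and triketones are written as one tautomer, and the C1–C11 labels above are also used for the corresponding atoms of the precursors.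

**Route**

Step 1
Reactants: 1 2-methylbenzene-1,3,5-triol; 2 2-methylpropanoyl chloride
Product: 3 1-(2,4,6-trihydroxy-3-methylphenyl)-2-methylpropan-1-one
Conditions: AlCl3 (3 equiv), PhNO2–CH2Cl2, 0 → 45 °C; aq. HCl work-up
Reagents that add atoms: 2-methylpropanoyl chloride, CC(C)C(=O)Cl
Why: Friedel–Crafts C-acylation of the symmetrical, highly activated triol at one of its two equivalent free ring positions; no stereocentre is formed.

Step 2
Reactants: 3 1-(2,4,6-trihydroxy-3-methylphenyl)-2-methylpropan-1-one; 4 1-bromo-3-methylbut-2-ene (prenyl bromide)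
Product: 5 (6S)-3,5-dihydroxy-6-methyl-6-(3-methylbut-2-en-1-yl)-2-(2-methylpropanoyl)cyclohexa-2,4-dien-1-one
Conditions: 4 (1.05 equiv), O-allyl-N-(9-anthracenylmethyl)cinchonidinium bromide (10 mol %), CsOH·H2O (2 equiv), toluene–CH2Cl2, −60 °C
Reagents that add atoms: prenyl bromide, CC(C)=CCBr
Why: Proposed new method: asymmetric phase-transfer alkylative dearomatisation, in which the phenoxide of 3 enters the organic phase as a contact ion pair with the chiral cinchonidinium cation and is C-alkylated (SN2) by prenyl bromide at the methyl-bearing ring carbon (future C7), the most electron-rich carbon and the one whose alkylation cannot be undone by re-aromatisation, the cation screening one enantiotopic face so that the quaternary carbon should form as (S) (the pseudo-enantiomeric cinchoninium salt is used if the induction is opposite); the closest known reaction types are the base-mediated dearomatising C-prenylation of C-methylated acylphloroglucinols and the enantioselective phase-transfer alkylative dearomatisation of acylphloroglucinols with cinchona ammonium salts.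

Step 3
Reactants: 5 (6S)-3,5-dihydroxy-6-methyl-6-(3-methylbut-2-en-1-yl)-2-(2-methylpropanoyl)cyclohexa-2,4-dien-1-one; 6 (E)-1,4-dibromobut-2-ene
Product: 8 1-ethenyl-8-hydroxy-5-methyl-5-(3-methylbut-2-en-1-yl)-7-(2-methylpropanoyl)spiro[2.5]oct-7-ene-4,6-dione (C5 as set in 5; both cyclopropane stereocentres as a mixture), via C-monoalkylated allylic bromide 7 (not isolated)
Conditions: NaOMe (3.1 equiv), MeOH, 0 °C; then 6 (1.2 equiv), 0 °C → rt
Reagents that add atoms: (E)-1,4-dibromobut-2-ene, BrC/C=C/CBr
Why: Double alkylation of the 1,3-dicarbonyl carbon of 5 (future C1) by the 1,4-dielectrophile, intermolecular SN2 C-alkylation followed by 3-exo-trig SN2' closure by the same carbon (the classical vinylcyclopropane synthesis from 1,3-dicarbonyl compounds), with the protic medium and sodium counter-ion chosen to favour attack through carbon over oxygen; the two cyclopropane stereocentres form as a mixture that does not matter because both are destroyed in step 4.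

Step 4
Reactants: 8 1-ethenyl-8-hydroxy-5-methyl-5-(3-methylbut-2-en-1-yl)-7-(2-methylpropanoyl)spiro[2.5]oct-7-ene-4,6-dione
Product: 9 3-ethenyl-10-hydroxy-4,4,7-trimethyl-9-(2-methylpropanoyl)tricyclo[5.3.1.0^{1,5}]undec-9-ene-8,11-dione (C1, C5 and C7 arranged as in 14; C3 as a mixture)
Conditions: PhSSPh (0.2 equiv), AIBN (0.1 equiv), benzene (0.01 M), 80 °C
Reagents that add atoms: none
Why: PhS• adds reversibly to the vinyl group, the cyclopropylcarbinyl radical opens the C1–C3 bond to the C1 radical stabilised by the C10 and C11 carbonyls, this radical closes 5-exo-trig onto C5 of the prenyl group (C1–C5, ring B, completing the bicyclo[3.2.1]octane), and the tertiary C4 radical closes 5-exo-trig onto C3 of the allyl sulfide (C3–C4, ring C), after which β-scission returns the vinyl group and PhS•, so the three-membered ring C1–C2–C3 has become the five-membered ring C1–C5 by taking up C4 and C5. The closest known reaction types are the thiyl-radical-catalysed [3+2] cycloaddition of 1,1-diacyl-2-vinylcyclopropanes with alkenes and the oxidative 5-exo/5-exo radical bicyclisation of prenylated dearomatised acylphloroglucinols on this same ring system. C1 is fixed by C7 because the C5–C6 bridge can span only one face of ring A; C5 should carry the CMe2 radical exo (syn to C11) because only that arrangement lets C4 reach C3, and the first closure of the stabilised radical is reversible, so the endo radical reverts. C3 forms without reliable control (two near-equivalent chair-like approaches) and is therefore erased in step 7 and set in step 8. The step needs cleavage of C1–C3 rather than C2–C3 (secured by the dicarbonyl stabilisation), attack on a single prenyl group (secured by leaving C9 unprenylated until step 5), and chain transfer without an H-donor (secured by catalytic PhSSPh at high dilution).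

Step 5
Reactants: 9 3-ethenyl-10-hydroxy-4,4,7-trimethyl-9-(2-methylpropanoyl)tricyclo[5.3.1.0^{1,5}]undec-9-ene-8,11-dione; 10 3-methylbut-2-en-1-yl acetate (prenyl acetate)
Product: 11 (1R,5R,7S,9S)-3-ethenyl-4,4,7-trimethyl-9-(3-methylbut-2-en-1-yl)-9-(2-methylpropanoyl)tricyclo[5.3.1.0^{1,5}]undecane-8,10,11-trione (C3 as a mixture)
Conditions: 10 (1.5 equiv), Pd(PPh3)4 (5 mol %), Et3N (1.2 equiv), THF, 25 → 45 °C
Reagents that add atoms: prenyl acetate, CC(=O)OCC=C(C)C
Why: Tsuji–Trost allylation of the acidic enolised β-triketone, in which the π-prenyl complex of divalent palladium is attacked at its unsubstituted terminus by the triketonate carbon C9 (O-prenyl enol ethers re-ionise under the conditions, so C-alkylation is the sink), and attack on the face syn to the C11 carbonyl bridge, away from the C5–C6 bridge, should place prenyl exo and the acyl group endo as in 14 (9S).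

Step 6
Reactants: 11 (1R,5R,7S,9S)-3-ethenyl-4,4,7-trimethyl-9-(3-methylbut-2-en-1-yl)-9-(2-methylpropanoyl)tricyclo[5.3.1.0^{1,5}]undecane-8,10,11-trione
Product: 12 (1R,5R,7S,9S)-3-acetyl-4,4,7-trimethyl-9-(3-methylbut-2-en-1-yl)-9-(2-methylpropanoyl)tricyclo[5.3.1.0^{1,5}]undecane-8,10,11-trione (C3 as a mixture)
Conditions: PdCl2 (10 mol %), CuCl (co-catalyst), O2 (1 atm), DMF–H2O (7:1), 25 °C
Reagents that add atoms: water, O
Why: Tsuji–Wacker oxidation, in which hydroxypalladation of the monosubstituted alkene at its internal carbon and β-hydride elimination give the methyl ketone while the trisubstituted prenyl alkene is inert to divalent palladium under these conditions; C3 stays a mixture.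

Step 7
Reactants: 12 (1R,5R,7S,9S)-3-acetyl-4,4,7-trimethyl-9-(3-methylbut-2-en-1-yl)-9-(2-methylpropanoyl)tricyclo[5.3.1.0^{1,5}]undecane-8,10,11-trione
Product: 13 3-acetyl-4,4,7-trimethyl-9-(3-methylbut-2-en-1-yl)-9-(2-methylpropanoyl)tricyclo[5.3.1.0^{1,5}]undec-2-ene-8,10,11-trione (C1, C5, C7 and C9 as in 14)
Conditions: IBX (2.5 equiv), 4-methoxypyridine N-oxide (2.5 equiv), DMSO, 25 → 40 °C
Reagents that add atoms: none
Why: IBX dehydrogenation of a ketone to its enone (through the enol and single-electron oxidation), where the acetyl group can desaturate only towards C3=C2, the ring ketones have no α-hydrogen and enolisation of the isobutyryl group next to the quaternary C9 is sterically disfavoured, so both C3 epimers should converge on one enone and the uncontrolled stereocentre is removed.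

Step 8
Reactants: 13 3-acetyl-4,4,7-trimethyl-9-(3-methylbut-2-en-1-yl)-9-(2-methylpropanoyl)tricyclo[5.3.1.0^{1,5}]undec-2-ene-8,10,11-trione
Product: 14 (1R,3R,5R,7S,9S)-3-acetyl-4,4,7-trimethyl-9-(3-methylbut-2-en-1-yl)-9-(2-methylpropanoyl)tricyclo[5.3.1.0^{1,5}]undecane-8,10,11-trione
Conditions: [(Ph3P)CuH]6 (5 mol %), (EtO)2MeSiH (1.5 equiv), t-BuOH (1.5 equiv), toluene, 0 → 25 °C; aq. NH4Cl
Reagents that add atoms: none
Why: Copper hydride conjugate reduction, in which hydride is delivered to C2 and the copper enolate is protonated at C3 by t-BuOH from the face opposite the C11 carbonyl, which sits pseudo-axially on the neighbouring ring-fusion carbon C1 and screens the other face, so hydrogen should enter anti and the acetyl group end up syn to C11 (3R); phosphine-ligated copper hydride leaves isolated ketones and the trisubstituted alkene untouched.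

**Compound list**

1 | 2-methylbenzene-1,3,5-triol | Cc1c(O)cc(O)cc1O | starting material
2 | 2-methylpropanoyl chloride | CC(C)C(=O)Cl | starting material
3 | 1-(2,4,6-trihydroxy-3-methylphenyl)-2-methylpropan-1-one | CC(C)C(=O)c1c(O)cc(O)c(C)c1O | intermediate
4 | 1-bromo-3-methylbut-2-ene (prenyl bromide) | CC(C)=CCBr | starting material
5 | (6S)-3,5-dihydroxy-6-methyl-6-(3-methylbut-2-en-1-yl)-2-(2-methylpropanoyl)cyclohexa-2,4-dien-1-one | CC(C)C(=O)C1=C(O)C=C(O)[C@](C)(CC=C(C)C)C1=O | intermediate
6 | (E)-1,4-dibromobut-2-ene | BrC/C=C/CBr | starting material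
7 | (6S)-4-[(2E)-4-bromobut-2-en-1-yl]-3,5-dihydroxy-6-methyl-6-(3-methylbut-2-en-1-yl)-2-(2-methylpropanoyl)cyclohexa-2,4-dien-1-one | CC(C)C(=O)C1=C(O)C(C/C=C/CBr)=C(O)[C@](C)(CC=C(C)C)C1=O | intermediate
8 | 1-ethenyl-8-hydroxy-5-methyl-5-(3-methylbut-2-en-1-yl)-7-(2-methylpropanoyl)spiro[2.5]oct-7-ene-4,6-dione (C5 as in 5; cyclopropane stereocentres as a mixture) | CC(C)C(=O)C1=C(O)C2(CC2C=C)C(=O)[C@](C)(CC=C(C)C)C1=O | intermediate
9 | 3-ethenyl-10-hydroxy-4,4,7-trimethyl-9-(2-methylpropanoyl)tricyclo[5.3.1.0^{1,5}]undec-9-ene-8,11-dione (C1, C5, C7 as in 14; C3 mixture) | C=CC1C[C@]23C(=O)[C@](C)(C[C@@H]2C1(C)C)C(=O)C(C(=O)C(C)C)=C3O | intermediate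
10 | 3-methylbut-2-en-1-yl acetate (prenyl acetate) | CC(=O)OCC=C(C)C | starting material
11 | (1R,5R,7S,9S)-3-ethenyl-4,4,7-trimethyl-9-(3-methylbut-2-en-1-yl)-9-(2-methylpropanoyl)tricyclo[5.3.1.0^{1,5}]undecane-8,10,11-trione (C3 mixture) | C=CC1C[C@]23C(=O)[C@](C)(C[C@@H]2C1(C)C)C(=O)[C@](CC=C(C)C)(C(=O)C(C)C)C3=O | intermediate
12 | (1R,5R,7S,9S)-3-acetyl-4,4,7-trimethyl-9-(3-methylbut-2-en-1-yl)-9-(2-methylpropanoyl)tricyclo[5.3.1.0^{1,5}]undecane-8,10,11-trione (C3 mixture) | CC(=O)C1C[C@]23C(=O)[C@](C)(C[C@@H]2C1(C)C)C(=O)[C@](CC=C(C)C)(C(=O)C(C)C)C3=O | intermediate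
13 | 3-acetyl-4,4,7-trimethyl-9-(3-methylbut-2-en-1-yl)-9-(2-methylpropanoyl)tricyclo[5.3.1.0^{1,5}]undec-2-ene-8,10,11-trione (C1, C5, C7, C9 as in 14) | CC(=O)C1=C[C@]23C(=O)[C@](C)(C[C@@H]2C1(C)C)C(=O)[C@](CC=C(C)C)(C(=O)C(C)C)C3=O | intermediate
14 | (1R,3R,5R,7S,9S)-3-acetyl-4,4,7-trimethyl-9-(3-methylbut-2-en-1-yl)-9-(2-methylpropanoyl)tricyclo[5.3.1.0^{1,5}]undecane-8,10,11-trione | CC(=O)[C@@H]1C[C@]23C(=O)[C@](C)(C[C@@H]2C1(C)C)C(=O)[C@](CC=C(C)C)(C(=O)C(C)C)C3=O | target

**Step count and risks**

Total step count: 8. Longest linear sequence: 8 steps (the route is fully linear from 1).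

The three steps most likely to fail:

Step 2 (Proposed new method). What may go wrong: weak enantiofacial discrimination in the ion pair, competing C-alkylation at the unsubstituted ring carbon, and a second alkylation of the product. Fallback with known chemistry, setting out from 3: base-mediated dearomatising prenylation (prenyl bromide, NaOMe, MeOH, 0 °C) should give the racemic dearomatised trione F1. Its acidic enol is then resolved as a salt with one enantiomer of 1-phenylethylamine by fractional crystallisation, taking the (S)-trione 1-phenylethylammonium salt F2 (the enantiomer of the amine is chosen so that it is this salt that crystallises). Acidification (aq. HCl, EtOAc) releases the (S)-trione, and the route is rejoined at 5.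

Step 3. What may go wrong: ring closure through an enolate oxygen instead of carbon (leading to a vinyldihydrofuran), or opening of the doubly activated cyclopropane by methoxide. Fallback, setting out from 5: Knoevenagel condensation with aqueous formaldehyde generates the methylene trione F3 in the flask. The ylide from allyl(dimethyl)sulfonium bromide and K2CO3 (EtOAc, rt) adds in a Michael sense to its exocyclic carbon to give the sulfonium betaine F4, and the enolate carbon then displaces dimethyl sulfide in a 3-exo-tet SN2 closure. This closure type is known to deliver spirocyclopropanes of cyclic 1,3-diones, and the route is rejoined at 8.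

Step 5. What may go wrong: O-prenylation prevailing over C-prenylation at the congested tricarbonyl carbon, or attack from the wrong face. Fallback, setting out from 9: O-alkylation of the enol with 3-chloro-3-methylbut-1-yne (CuCl2 cat., DBU, MeCN, 0 °C) gives the 1,1-dimethylpropargyl enol ether F5. Semihydrogenation (H2, Pd/CaCO3 poisoned with Pb(OAc)2, quinoline) gives the 1,1-dimethylallyl enol ether F6. Its Claisen rearrangement (toluene, 80 °C) carries the allyl unit from oxygen to C9 across the open exo face with allylic inversion, so the prenyl group arrives as the linear isomer, and the route is rejoined at 11.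

Further compounds
F1 | step 2 | racemic 3,5-dihydroxy-6-methyl-6-(3-methylbut-2-en-1-yl)-2-(2-methylpropanoyl)cyclohexa-2,4-dien-1-one | CC(C)C(=O)C1=C(O)C=C(O)C(C)(CC=C(C)C)C1=O
F2 | step 2 | 1-phenylethylammonium salt of the (S)-trione 5 (the structure does not show the hand of the amine) | CC(C)C(=O)C1=C([O-])C=C(O)[C@](C)(CC=C(C)C)C1=O.CC([NH3+])c1ccccc1
F3 | step 3 | (6S)-3-hydroxy-6-methyl-4-methylidene-6-(3-methylbut-2-en-1-yl)-2-(2-methylpropanoyl)cyclohex-2-ene-1,5-dione | CC(C)C(=O)C1=C(O)C(=C)C(=O)[C@](C)(CC=C(C)C)C1=O
F4 | step 3 | sulfonium betaine from F3 and the allyl(dimethyl)sulfonium ylide | CC(C)C(=O)C1=C(O)C(CC(C=C)[S+](C)C)=C([O-])[C@](C)(CC=C(C)C)C1=O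
F5 | step 5 | 10-O-(2-methylbut-3-yn-2-yl) enol ether of 9 | C=CC1C[C@]23C(=O)[C@](C)(C[C@@H]2C1(C)C)C(=O)C(C(=O)C(C)C)=C3OC(C)(C)C#C
F6 | step 5 | 10-O-(2-methylbut-3-en-2-yl) enol ether of 9 | C=CC1C[C@]23C(=O)[C@](C)(C[C@@H]2C1(C)C)C(=O)C(C(=O)C(C)C)=C3OC(C)(C)C=C
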